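**Retrosynthetic overview**
- Target 18 comes from thermolysis of both N-Boc groups of quinone 17, and 17 from oxidative demethylation of the bis-Boc 3,6-bis(indol-3-yl)-1,2,4,5-tetramethoxybenzene 16. The quinone ring is carried as its tetramethyl ether from step 1.
- Feature used: in indole B the prenyl group is on C7, next to C7a and so ortho to N1, and C3 is bonded to the central six-membered ring. The pyrrole ring (N1, C2, C3, C3a, C7a) is therefore cut at C3–C3a and N1–C2 into 2-iodo-6-prenylaniline 13 and the aryl(trimethylsilyl)alkyne 7.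
- Alkyne 7 comes from dibromide 3 by one Suzuki coupling (indole A, bought as its N-Boc 3-boronate 4) and one Sonogashira coupling; 3 comes from bromination of 1,2,4,5-tetramethoxybenzene 1.
- Aniline 13 comes from 2-iodoaniline 8 by N-(1,1-dimethylpropargyl)ation, semihydrogenation and an acid-promoted aromatic aza-Claisen shift.
- Ring order: the central ring and indole A come from starting materials; the pyrrole ring of indole B is the only ring formed (step 7); the quinone is unveiled in step 10.

Key step: step 7

Remark: the target has no stereocentre and its only non-ring C=C carries two methyl groups, so no stereocontrol is needed. Indole B is given a Boc group before the oxidation so that no free indole N–H meets tetravalent cerium.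

Step 1
Reactants: 1 1,2,4,5-tetramethoxybenzene
Product: 3 1,4-dibromo-2,3,5,6-tetramethoxybenzene, via monobromide 2 (not isolated)
Conditions: Br2 (2.2 equiv), CH2Cl2, 0 °C to rt
Reagents that add atoms: bromine, BrBr
Why: Electrophilic aromatic bromination: the two free ring positions of 1 are each flanked by two methoxy groups and para to one another, so two equivalents of Br2 should brominate both with no regiochemical choice.

Step 2
Reactants: 3 1,4-dibromo-2,3,5,6-tetramethoxybenzene (3 equiv); 4 tert-butyl 3-(4,4,5,5-tetramethyl-1,3,2-dioxaborolan-2-yl)indole-1-carboxylate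
Product: 5 tert-butyl 3-(4-bromo-2,3,5,6-tetramethoxyphenyl)indole-1-carboxylate
Conditions: Pd(PPh3)4 (5 mol %), 2 M aq. Na2CO3, DME, 80 °C; excess 3 recovered
Reagents that add atoms: none
Why: Suzuki–Miyaura coupling: zerovalent palladium inserts into one C–Br bond of 3 and the carbonate-activated indol-3-yl boronate transmetalates, the threefold excess of the symmetric dibromide biasing the statistics toward mono-coupling.

Step 3
Reactants: 5 tert-butyl 3-(4-bromo-2,3,5,6-tetramethoxyphenyl)indole-1-carboxylate; 6 ethynyltrimethylsilane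
Product: 7 tert-butyl 3-{2,3,5,6-tetramethoxy-4-[(trimethylsilyl)ethynyl]phenyl}indole-1-carboxylate
Conditions: Pd(PhCN)2Cl2 (5 mol %), [HP(t-Bu)3]BF4 (10 mol %), CuI (5 mol %), i-Pr2NH, dioxane, 60 °C, sealed tube
Reagents that add atoms: none
Why: Sonogashira coupling: the electron-rich, di-ortho-substituted C–Br bond needs the bulky, strongly donating P(t-Bu)3 ligand for oxidative addition, after which the copper acetylide of 6 transmetalates and reductive elimination forms the aryl–alkyne bond, the amine base leaving the C–Si bond intact.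

Step 4
Reactants: 8 2-iodoaniline; 9 3-chloro-3-methylbut-1-yne
Product: 10 2-iodo-N-(2-methylbut-3-yn-2-yl)aniline
Conditions: CuCl (10 mol %), Cu powder, Et3N, THF, 0 °C to rt
Reagents that add atoms: none
Why: Copper-catalysed propargylic amination: the copper acetylide of 9 ionises the tertiary chloride so that the weakly nucleophilic aniline nitrogen attacks the quaternary carbon once only, Et3N taking up HCl.

Step 5
Reactants: 10 2-iodo-N-(2-methylbut-3-yn-2-yl)aniline
Product: 11 2-iodo-N-(2-methylbut-3-en-2-yl)aniline
Conditions: H2 (1 atm), Pd/CaCO3 poisoned with Pb(OAc)2 (Lindlar catalyst), quinoline, EtOAc, rt, stopped after 1 equiv H2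
Reagents that add atoms: none
Why: Lindlar semihydrogenation: the terminal alkyne is reduced to the vinyl group, and the poisoned palladium surface together with quinoline should hold back both over-reduction and hydrogenolysis of the C–I bond.

Step 6
Reactants: 11 2-iodo-N-(2-methylbut-3-en-2-yl)aniline
Product: 13 2-iodo-6-(3-methylbut-2-enyl)aniline, via dienimine 12 (not isolated)
Conditions: p-TsOH·H2O (0.2 equiv), MeCN/H2O 10:1, 70 °C
Reagents that add atoms: none
Why: Acid-promoted aromatic aza-Claisen ([3,3]-sigmatropic) rearrangement: the N-protonated 1,1-dimethylallylaniline shifts its allyl unit with inversion to the only free ortho carbon, turning the reverse-prenyl group on nitrogen into a normal prenyl group on carbon, and tautomerisation of dienimine 12 restores the aniline.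

Step 7
Reactants: 7 tert-butyl 3-{2,3,5,6-tetramethoxy-4-[(trimethylsilyl)ethynyl]phenyl}indole-1-carboxylate; 13 2-iodo-6-(3-methylbut-2-enyl)aniline (1.5 equiv)
Product: 14 tert-butyl 3-{2,3,5,6-tetramethoxy-4-[7-(3-methylbut-2-enyl)-2-(trimethylsilyl)-1H-indol-3-yl]phenyl}indole-1-carboxylate
Conditions: Pd(OAc)2 (10 mol %), LiCl (1 equiv), Na2CO3 (3 equiv), DMF, 100 °C
Reagents that add atoms: none
Why: Pd(OAc)2 is reduced in the flask to zerovalent palladium, which inserts into the C–I bond of 13; the chloride-ligated arylpalladium species binds alkyne 7 and adds across it in a syn fashion, the aryl carbon bonding to the alkyne carbon that carries the tetramethoxyphenyl ring (the future C3–C3a bond) and palladium to the silyl-bearing carbon. The aniline nitrogen then displaces halide, HI going to Na2CO3, and C–N reductive elimination from the six-membered azapalladacycle forms N1–C2 and returns zerovalent palladium. The closest known reaction is the Larock heteroannulation of 2-iodoanilines with aryl(trialkylsilyl)acetylenes, which gives 2-silyl-3-arylindoles. The pyrrole ring of indole B is closed as a formal [3+2] annulation, one bond by intermolecular carbopalladation and the ring-closing bond by reductive elimination at nitrogen; no stereocentre is formed. The selectivity needed is the direction of alkyne insertion: the Me3Si group, by its tetrahedral bulk and its stabilisation of an alpha C–Pd bond, takes the carbon next to palladium and so ends at C2, which places the central ring at C3, while the position of iodine in 13 fixes the prenyl group at C7. The trisubstituted prenyl alkene is a poor partner for carbopalladation and sits meta to the palladium-bearing carbon, so neither an intermolecular nor an intramolecular Heck reaction should compete.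

Step 8
Reactants: 14 tert-butyl 3-{2,3,5,6-tetramethoxy-4-[7-(3-methylbut-2-enyl)-2-(trimethylsilyl)-1H-indol-3-yl]phenyl}indole-1-carboxylate
Product: 15 tert-butyl 3-{2,3,5,6-tetramethoxy-4-[7-(3-methylbut-2-enyl)-1H-indol-3-yl]phenyl}indole-1-carboxylate
Conditions: Bu4NF (1.5 equiv, 1 M in THF), THF, 0 °C to rt
Reagents that add atoms: none
Why: Fluoride-induced protodesilylation: fluoride attacks silicon, the C2–Si bond of the 2-silylindole breaks because the sp2 carbanion next to nitrogen is a good leaving group, and water in the reagent protonates C2, while at or below room temperature the N-Boc group of indole A should stay on.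

Step 9
Reactants: 15 tert-butyl 3-{2,3,5,6-tetramethoxy-4-[7-(3-methylbut-2-enyl)-1H-indol-3-yl]phenyl}indole-1-carboxylate
Product: 16 tert-butyl 3-{4-[1-(tert-butoxycarbonyl)indol-3-yl]-2,3,5,6-tetramethoxyphenyl}-7-(3-methylbut-2-enyl)indole-1-carboxylate
Conditions: Boc2O (2 equiv), DMAP (0.2 equiv), MeCN, rt
Reagents that add atoms: di-tert-butyl dicarbonate, CC(C)(C)OC(=O)OC(=O)OC(C)(C)C
Why: DMAP-catalysed N-acylation (Boc protection): the acylpyridinium formed from Boc2O carbamoylates the free indole nitrogen, which removes the last electron-rich N–H before the oxidation and would also re-protect any indole A nitrogen laid bare in steps 7 and 8.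

Step 10
Reactants: 16 tert-butyl 3-{4-[1-(tert-butoxycarbonyl)indol-3-yl]-2,3,5,6-tetramethoxyphenyl}-7-(3-methylbut-2-enyl)indole-1-carboxylate
Product: 17 tert-butyl 3-{4-[1-(tert-butoxycarbonyl)indol-3-yl]-2,5-dimethoxy-3,6-dioxocyclohexa-1,4-dien-1-yl}-7-(3-methylbut-2-enyl)indole-1-carboxylate
Conditions: (NH4)2Ce(NO3)6 (2.5 equiv), MeCN/H2O 4:1, 0 °C, short reaction time
Reagents that add atoms: water, O
Why: Oxidative demethylation of a hydroquinone dimethyl ether by tetravalent cerium: two one-electron oxidations of the tetraalkoxybenzene, the most electron-rich ring now that both indoles carry Boc, with attack of water at a para pair of methoxy-bearing carbons and loss of two MeOH should give the 2,5-dimethoxy-1,4-quinone, and both para pairs lead to the same product.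

Step 11
Reactants: 17 tert-butyl 3-{4-[1-(tert-butoxycarbonyl)indol-3-yl]-2,5-dimethoxy-3,6-dioxocyclohexa-1,4-dien-1-yl}-7-(3-methylbut-2-enyl)indole-1-carboxylate
Product: 18 2,5-dimethoxy-3-(1H-indol-3-yl)-6-[7-(3-methylbut-2-enyl)-1H-indol-3-yl]cyclohexa-2,5-diene-1,4-dione
Conditions: neat under argon (or in Ph2O), 180 °C
Reagents that add atoms: none
Why: Thermolytic cleavage of N-Boc groups: each tert-butyl carbamate fragments to 2-methylpropene and a carbamic acid that loses CO2, a neutral, reagent-free unmasking that should leave the vinylogous-ester methoxy groups, the quinone and the prenyl alkene untouched.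

**Compound list**
1 | 1,2,4,5-tetramethoxybenzene | COc1cc(OC)c(OC)cc1OC | starting material
2 | 1-bromo-2,3,5,6-tetramethoxybenzene (monobromide) | COc1cc(OC)c(OC)c(Br)c1OC | intermediate
3 | 1,4-dibromo-2,3,5,6-tetramethoxybenzene | COc1c(Br)c(OC)c(OC)c(Br)c1OC | intermediate
4 | tert-butyl 3-(4,4,5,5-tetramethyl-1,3,2-dioxaborolan-2-yl)indole-1-carboxylate | CC(C)(C)OC(=O)n1cc(B2OC(C)(C)C(C)(C)O2)c2ccccc12 | starting material
5 | tert-butyl 3-(4-bromo-2,3,5,6-tetramethoxyphenyl)indole-1-carboxylate | COc1c(Br)c(OC)c(OC)c(-c2cn(C(=O)OC(C)(C)C)c3ccccc23)c1OC | intermediate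
6 | ethynyltrimethylsilane | C#C[Si](C)(C)C | starting material
7 | tert-butyl 3-{2,3,5,6-tetramethoxy-4-[(trimethylsilyl)ethynyl]phenyl}indole-1-carboxylate | C[Si](C)(C)C#Cc1c(OC)c(OC)c(-c2cn(C(=O)OC(C)(C)C)c3ccccc23)c(OC)c1OC | intermediate
8 | 2-iodoaniline | Nc1ccccc1I | starting material
9 | 3-chloro-3-methylbut-1-yne | C#CC(C)(C)Cl | starting material
10 | 2-iodo-N-(2-methylbut-3-yn-2-yl)aniline | C#CC(C)(C)Nc1ccccc1I | intermediate
11 | 2-iodo-N-(2-methylbut-3-en-2-yl)aniline | C=CC(C)(C)Nc1ccccc1I | intermediate
12 | 2-iodo-6-(3-methylbut-2-enyl)cyclohexa-2,4-dien-1-imine (dienimine, racemic, present as its iminium salt) | N=C1C(I)=CC=CC1CC=C(C)C | intermediate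
13 | 2-iodo-6-(3-methylbut-2-enyl)aniline | Nc1c(I)cccc1CC=C(C)C | intermediate
14 | tert-butyl 3-{2,3,5,6-tetramethoxy-4-[7-(3-methylbut-2-enyl)-2-(trimethylsilyl)-1H-indol-3-yl]phenyl}indole-1-carboxylate | COc1c(OC)c(-c2c([Si](C)(C)C)[nH]c3c(CC=C(C)C)cccc23)c(OC)c(OC)c1-c1cn(C(=O)OC(C)(C)C)c2ccccc12 | intermediate
15 | tert-butyl 3-{2,3,5,6-tetramethoxy-4-[7-(3-methylbut-2-enyl)-1H-indol-3-yl]phenyl}indole-1-carboxylate | COc1c(OC)c(-c2c[nH]c3c(CC=C(C)C)cccc23)c(OC)c(OC)c1-c1cn(C(=O)OC(C)(C)C)c2ccccc12 | intermediate
16 | tert-butyl 3-{4-[1-(tert-butoxycarbonyl)indol-3-yl]-2,3,5,6-tetramethoxyphenyl}-7-(3-methylbut-2-enyl)indole-1-carboxylate | COc1c(OC)c(-c2cn(C(=O)OC(C)(C)C)c3c(CC=C(C)C)cccc23)c(OC)c(OC)c1-c1cn(C(=O)OC(C)(C)C)c2ccccc12 | intermediate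
17 | tert-butyl 3-{4-[1-(tert-butoxycarbonyl)indol-3-yl]-2,5-dimethoxy-3,6-dioxocyclohexa-1,4-dien-1-yl}-7-(3-methylbut-2-enyl)indole-1-carboxylate | COC1=C(c2cn(C(=O)OC(C)(C)C)c3ccccc23)C(=O)C(OC)=C(c2cn(C(=O)OC(C)(C)C)c3c(CC=C(C)C)cccc23)C1=O | intermediate
18 | 2,5-dimethoxy-3-(1H-indol-3-yl)-6-[7-(3-methylbut-2-enyl)-1H-indol-3-yl]cyclohexa-2,5-diene-1,4-dione | COC1=C(c2c[nH]c3ccccc23)C(=O)C(OC)=C(c2c[nH]c3c(CC=C(C)C)cccc23)C1=O | target

**Step count**
Total: 11 steps. Longest linear sequence: 8 steps (1 → 3 → 5 → 7 → 14 → 15 → 16 → 17 → 18; the branch from 8 is equally long).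

**Steps most likely to fail**

Step 7. Insertion of the doubly hindered alkyne may be slower than decay of the arylpalladium species (reduction or homocoupling of 13). Carbonate may also strip the alkynyl silyl group, so that a coupling–cyclisation path leads to the 2-aryl isomer, or the bulk of the di-ortho-methoxyaryl group may erode the sense of insertion. The fallback builds indole B first and joins it to the core by Suzuki coupling; it sets out from 13 and returns at 16. Sonogashira coupling of 13 with 6 (Pd(PPh3)2Cl2, CuI, Et3N, rt) should give 2-(3-methylbut-2-enyl)-6-[(trimethylsilyl)ethynyl]aniline F1. Bu4NF in refluxing THF should remove silicon and bring about 5-endo cyclisation to 7-(3-methylbut-2-enyl)-1H-indole F2. Boc2O/DMAP should give tert-butyl 7-(3-methylbut-2-enyl)indole-1-carboxylate F3. C–H borylation with [Ir(OMe)(cod)]2, 4,4'-di-tert-butyl-2,2'-bipyridine and B2pin2, which the N-Boc group steers to C3, should give tert-butyl 7-(3-methylbut-2-enyl)-3-(4,4,5,5-tetramethyl-1,3,2-dioxaborolan-2-yl)indole-1-carboxylate F4. Suzuki coupling of F4 with bromide 5 (Pd(PPh3)4, aq. Na2CO3, DME, 80 °C) then gives 16 directly, so steps 8 and 9 are skipped.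

Step 10. Tetravalent cerium may oxidise the indole rings or the prenyl double bond along with, or instead of, the central ring, or water may attack an ortho pair of methoxy-bearing carbons and lead to an ortho-quinone. The fallback unveils the quinone in two stages under potential control; it sets out from 16 and returns at 17. Anodic oxidation of 16 at a carbon anode in MeOH/THF (LiClO4, 2,6-lutidine, constant potential just above the first oxidation wave of the central ring) should give the quinone bis(dimethyl ketal) tert-butyl 3-{4-[1-(tert-butoxycarbonyl)indol-3-yl]-2,3,3,5,6,6-hexamethoxycyclohexa-1,4-dien-1-yl}-7-(3-methylbut-2-enyl)indole-1-carboxylate F5. Brief hydrolysis with aqueous AcOH at rt should then release 17 with both Boc groups in place.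

Step 2. Mono-selectivity may be lost: the second C–Br bond of the first-formed product may couple before the catalyst leaves the ring, giving the symmetric bis(indolyl) compound, and protodeboronation of 4 is a further drain. The fallback differentiates the two halogens first; it sets out from 3 and returns at 5. Bromine–lithium exchange with one equivalent of n-BuLi (THF, −78 °C) followed by I2 should give 1-bromo-4-iodo-2,3,5,6-tetramethoxybenzene F6. Suzuki coupling of 4 at the C–I bond (Pd(PPh3)4, aq. Na2CO3, DME, 60 °C) should leave the bromide in place and give 5.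

**Further compounds**
F1 | step 7 | 2-(3-methylbut-2-enyl)-6-[(trimethylsilyl)ethynyl]aniline | Nc1c(CC=C(C)C)cccc1C#C[Si](C)(C)C
F2 | step 7 | 7-(3-methylbut-2-enyl)-1H-indole | CC(C)=CCc1cccc2cc[nH]c12
F3 | step 7 | tert-butyl 7-(3-methylbut-2-enyl)indole-1-carboxylate | CC(C)=CCc1cccc2ccn(C(=O)OC(C)(C)C)c12
F4 | step 7 | tert-butyl 7-(3-methylbut-2-enyl)-3-(4,4,5,5-tetramethyl-1,3,2-dioxaborolan-2-yl)indole-1-carboxylate | CC(C)=CCc1cccc2c(B3OC(C)(C)C(C)(C)O3)cn(C(=O)OC(C)(C)C)c12
F5 | step 10 | tert-butyl 3-{4-[1-(tert-butoxycarbonyl)indol-3-yl]-2,3,3,5,6,6-hexamethoxycyclohexa-1,4-dien-1-yl}-7-(3-methylbut-2-enyl)indole-1-carboxylate | COC1=C(c2cn(C(=O)OC(C)(C)C)c3ccccc23)C(OC)(OC)C(OC)=C(c2cn(C(=O)OC(C)(C)C)c3c(CC=C(C)C)cccc23)C1(OC)OC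
F6 | step 2 | 1-bromo-4-iodo-2,3,5,6-tetramethoxybenzene | COc1c(Br)c(OC)c(OC)c(I)c1OC
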